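**Retrosynthetic overview**
1. The butenolide is carried as a 2-silylfuran and unmasked last with peracid; it is joined at C11–C12 by opening a C9/C11 spiro-epoxide, which comes from a C9 ketone (methylenation, α-face epoxidation) and fixes the 9α-hydroxyl.
2. Ring B is disconnected at C5–C6: a titanium-mediated reductive keto–ester cyclisation (McMurry coupling) of a monocyclic keto ester gives, after enol ether hydrolysis, the trans-decal-6-one, which is reduced to the 6β-alcohol.
3. Enabling feature: C5 of ring A lies between two quaternary carbons (C4 with its gem-dimethyl group and C10), so a C5 ketone cannot enolise and stays inert while the chain is built, and C6 is oxygenated, so it can enter as an ester carbonyl placed 1,6 to that ketone.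
4. Chain C6–C9: crotylboration of a C9 aldehyde (sets C8), then hydroboration and oxidation; C10: palladium-catalysed decarboxylative asymmetric allylation of 2,2,6-trimethylcyclohexanone, the allyl group being trimmed to the aldehyde.
5. Ring order: ring A is bought, ring B is closed in step 9, the butenolide ring is revealed in step 19.

Key step: step 9

Remark: labdane numbering is used (ring A: C1–C5 and C10; ring B: C5–C10; C17 on C8; C18 and C19 on C4; C20 on C10); β is the face of C20, and the target is the (5S,6R,8R,9R,10S) isomer (6β-OAc, 8α-Me, 9α-OH, trans ring fusion).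
Remark: the sense of induction in steps 2 and 5 is taken from the parent ketone and aldehyde series; C9 is a temporary centre until step 13 and the 8α-methyl group is the equatorial epimer of ketone 24, so only step 2 is critical for the absolute configuration.

**Step 1**
Reactants: 1 2,2,6-trimethylcyclohexan-1-one; 2 allyl chloroformate
Product: 4 allyl 2,6,6-trimethylcyclohex-1-en-1-yl carbonate, via lithium enolate 3 (not isolated)
Conditions: LiN(SiMe3)2, THF, 0 °C; then 2, −78 → 23 °C
Reagents that add atoms: none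
Why: the ketone has a single enolisable position, so deprotonation gives one tetrasubstituted lithium enolate, which the hard chloroformate acylates on oxygen (enol carbonate formation).

**Step 2**
Reactants: 4 allyl 2,6,6-trimethylcyclohex-1-en-1-yl carbonate
Product: 5 (R)-2-allyl-2,6,6-trimethylcyclohexan-1-one
Conditions: Pd2(dba)3 (2.5 mol%), (R)-t-BuPHOX (6.25 mol%), THF, 25 °C
Reagents that add atoms: none
Why: decarboxylative asymmetric allylic alkylation (Tsuji allylation), in which zerovalent palladium ionises the allyl carbonate, CO2 is lost and the enolate recombines with the allyl fragment inside the chiral phosphinooxazoline pocket, setting the quaternary centre (later C10) as (R), the (S)-ligand being known to give the (S)-ketone in this ketone series.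

**Step 3**
Reactants: 5 (R)-2-allyl-2,6,6-trimethylcyclohexan-1-one
Product: 6 (R)-2,2,6-trimethyl-6-[(E)-prop-1-en-1-yl]cyclohexan-1-one
Conditions: PdCl2(MeCN)2 (5 mol%), toluene, 60 °C
Reagents that add atoms: none
Why: palladium-hydride alkene isomerisation moves the terminal double bond to the more stable internal (E) position and stops there because the next carbon is quaternary.

**Step 4**
Reactants: 6 (R)-2,2,6-trimethyl-6-[(E)-prop-1-en-1-yl]cyclohexan-1-one
Product: 8 (1R)-1,3,3-trimethyl-2-oxocyclohexane-1-carbaldehyde, via ozonide 7 (not isolated)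
Conditions: O3, CH2Cl2, −78 °C; then Me2S, −78 → 23 °C
Reagents that add atoms: ozone, [O-][O+]=O
Why: ozonolysis with reductive work-up cleaves the propenyl group to the aldehyde (future C9), and the quaternary α-carbon keeps this β-keto aldehyde from enolising or epimerising.

**Step 5**
Reactants: 8 (1R)-1,3,3-trimethyl-2-oxocyclohexane-1-carbaldehyde; 9 (E)-but-2-ene
Product: 13 (2R)-2-[(1R,2R)-1-hydroxy-2-methylbut-3-en-1-yl]-2,6,6-trimethylcyclohexan-1-one, via (E)-crotylpotassium 10 (not isolated), via crotylborane 11 (not isolated), via borinate 12 (not isolated)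
Conditions: 9, KOt-Bu, n-BuLi, THF, −78 → −45 °C; (+)-Ipc2BOMe (antipode from (−)-α-pinene), −78 °C; BF3·OEt2; then 8, −78 °C; then pH 7 phosphate buffer, MeOH, 30% H2O2, 0 → 23 °C
Reagents that add atoms: none
Why: Brown crotylboration through a closed chair transition state, in which the (E)-crotyl geometry gives the anti adduct and the isopinocampheyl groups of the (−)-α-pinene series direct attack to the Re face of the aldehyde, setting C8 as (R) while the hindered non-enolisable ring ketone stays untouched and the buffered oxidative work-up avoids retro-aldol cleavage.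

**Step 6**
Reactants: 13 (2R)-2-[(1R,2R)-1-hydroxy-2-methylbut-3-en-1-yl]-2,6,6-trimethylcyclohexan-1-one
Product: 14 (2R)-2-[(1R,2R)-1-(tert-butyldimethylsilyloxy)-2-methylbut-3-en-1-yl]-2,6,6-trimethylcyclohexan-1-one
Conditions: TBSOTf, 2,6-lutidine, CH2Cl2, −78 → 0 °C
Reagents that add atoms: tert-butyldimethylsilyl trifluoromethanesulfonate, CC(C)(C)[Si](C)(C)OS(=O)(=O)C(F)(F)F
Why: the reactive silyl triflate protects the hindered neopentyl-type alcohol, which blocks retro-aldol cleavage and later lactonisation onto C6.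

**Step 7**
Reactants: 14 (2R)-2-[(1R,2R)-1-(tert-butyldimethylsilyloxy)-2-methylbut-3-en-1-yl]-2,6,6-trimethylcyclohexan-1-one
Product: 16 (2R)-2-[(1R,2R)-1-(tert-butyldimethylsilyloxy)-4-hydroxy-2-methylbutyl]-2,6,6-trimethylcyclohexan-1-one, via alkylborane 15 (not isolated)
Conditions: 9-BBN, THF, 0 → 23 °C; then NaOH (3 M), 30% H2O2, 0 → 23 °C
Reagents that add atoms: hydrogen peroxide, OO
Why: anti-Markovnikov hydroboration–oxidation of the terminal alkene gives the primary alcohol at C6, and 9-BBN does not reduce the 2,2,6,6-tetrasubstituted ketone at ambient temperature.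

**Step 8**
Reactants: 16 (2R)-2-[(1R,2R)-1-(tert-butyldimethylsilyloxy)-4-hydroxy-2-methylbutyl]-2,6,6-trimethylcyclohexan-1-one
Product: 18 methyl (3R,4R)-4-(tert-butyldimethylsilyloxy)-3-methyl-4-[(1R)-1,3,3-trimethyl-2-oxocyclohexyl]butanoate, via carboxylic acid 17 (not isolated)
Conditions: TEMPO (20 mol%), PhI(OAc)2, MeCN/H2O (1:1), 23 °C; concentrate; then Me3SiCHN2, toluene/MeOH, 0 °C
Reagents that add atoms: water, O; trimethylsilyldiazomethane, C[Si](C)(C)C=[N+]=[N-]
Why: oxoammonium (TEMPO) oxidation takes the primary alcohol through the aldehyde hydrate to the acid, which the diazoalkane methylates, with no α-stereocentre at risk and the silyl ether and hindered ketone inert.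

**Step 9**
Reactants: 18 methyl (3R,4R)-4-(tert-butyldimethylsilyloxy)-3-methyl-4-[(1R)-1,3,3-trimethyl-2-oxocyclohexyl]butanoate
Product: 20 (3R,4R,4aS,8aS)-4-(tert-butyldimethylsilyloxy)-3,4a,8,8-tetramethyloctahydronaphthalen-1(2H)-one (6-oxo; 5α-H; 8α-Me; 9α-OTBS), via enol ether 19 (not isolated)
Conditions: TiCl3, LiAlH4 (Ti:Al 2:1), DME, reflux, 1 h; Et3N; then 18 added over 24 h (syringe pump, final 0.005 M), reflux; aq. K2CO3, filtration; then 1 M HCl, THF, 0 → 23 °C
Reagents that add atoms: water, O
Why: Low-valent titanium made from TiCl3 and LiAlH4 reduces the C5 ketone to a titanium-bound ketyl, which adds to the tethered ester carbonyl C6, and the resulting titanium 1,2-diolate is deoxygenated on the metal to the cyclic methyl enol ether 19, which dilute acid hydrolyses to ketone 20. The closest known reaction type is the titanium-induced keto ester cyclisation (McMurry coupling of a ketone with an ester), which turns acyclic keto esters into cycloalkanones. Ring B closes in the 6-exo-trig mode (C5 attacks the exocyclic ester C=O through the C10–C9–C8–C7 tether), and the non-enolisable 2,2,6,6-tetrasubstituted C5 ketone cannot undergo aldol or enolisation side reactions in the amine-buffered medium. The one new stereocentre, C5, is set when the enol ether is protonated: the proton enters axially from the α face, anti to the axial C10 and C4β methyl groups, so the trans-fused decalone forms under kinetic control. The step needs intramolecular ketone–ester coupling to win over intermolecular pinacol dimerisation and over plain reduction of the ketone, which is secured by slow addition at high dilution and by the quaternary C10 holding the ester chain next to the ketone; the C9 silyl ether and the C8 centre are not touched.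

**Step 10**
Reactants: 20 (3R,4R,4aS,8aS)-4-(tert-butyldimethylsilyloxy)-3,4a,8,8-tetramethyloctahydronaphthalen-1(2H)-one
Product: 21 (1R,3R,4R,4aS,8aS)-4-(tert-butyldimethylsilyloxy)-3,4a,8,8-tetramethyldecahydronaphthalen-1-ol (6β-OH)
Conditions: NaBH4, MeOH/THF (1:1), 0 → 23 °C
Reagents that add atoms: none
Why: hydride is delivered to the α face of the C6 carbonyl because the β face is shielded by the syn-axial C10 and C4β methyl groups, which gives the axial 6β-alcohol as in other 6-oxo-4,4,10-trimethyl-trans-decalins.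

**Step 11**
Reactants: 21 (1R,3R,4R,4aS,8aS)-4-(tert-butyldimethylsilyloxy)-3,4a,8,8-tetramethyldecahydronaphthalen-1-ol
Product: 22 (1R,3R,4R,4aS,8aS)-4-(tert-butyldimethylsilyloxy)-3,4a,8,8-tetramethyldecahydronaphthalen-1-yl acetate
Conditions: Ac2O, DMAP, pyridine, 50 °C
Reagents that add atoms: acetic anhydride, CC(=O)OC(C)=O
Why: DMAP-catalysed acylation of the only free hydroxyl group, heated because this axial alcohol is hindered.

**Step 12**
Reactants: 22 (1R,3R,4R,4aS,8aS)-4-(tert-butyldimethylsilyloxy)-3,4a,8,8-tetramethyldecahydronaphthalen-1-yl acetate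
Product: 23 (1R,3R,4R,4aS,8aS)-4-hydroxy-3,4a,8,8-tetramethyldecahydronaphthalen-1-yl acetate (9α-OH)
Conditions: HF·pyridine, THF/pyridine, 0 → 40 °C
Reagents that add atoms: none
Why: fluoride-driven cleavage of the Si–O bond frees the C9 alcohol, and the acetate is stable in this mildly acidic medium.

**Step 13**
Reactants: 23 (1R,3R,4R,4aS,8aS)-4-hydroxy-3,4a,8,8-tetramethyldecahydronaphthalen-1-yl acetate
Product: 24 (1R,3R,4aS,8aS)-3,4a,8,8-tetramethyl-4-oxodecahydronaphthalen-1-yl acetate (9-oxo; 8α-Me)
Conditions: Dess–Martin periodinane, NaHCO3, CH2Cl2, 23 °C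
Reagents that add atoms: none
Why: Dess–Martin oxidation of the secondary alcohol under buffered conditions gives the C9 ketone without epimerisation, the C8 methyl group already being in the equatorial, thermodynamically preferred orientation.

**Step 14**
Reactants: 24 (1R,3R,4aS,8aS)-3,4a,8,8-tetramethyl-4-oxodecahydronaphthalen-1-yl acetate
Product: 25 (1R,3R,4aS,8aS)-3,4a,8,8-tetramethyl-4-methylidenedecahydronaphthalen-1-yl acetate
Conditions: Zn, CH2Br2, TiCl4, THF/CH2Cl2, 0 → 23 °C
Reagents that add atoms: dibromomethane, BrCBr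
Why: Lombardo–Takai methylenation, whose non-basic zinc–titanium methylene reagent olefinates hindered, epimerisable ketones and leaves esters alone, so the acetate and the C8 centre survive.

**Step 15**
Reactants: 25 (1R,3R,4aS,8aS)-3,4a,8,8-tetramethyl-4-methylidenedecahydronaphthalen-1-yl acetate
Product: 26 the 9α,11-epoxide of 25 (spiro-oxirane at C9 with the oxygen on the α face; 9R)
Conditions: mCPBA, NaHCO3, CH2Cl2, 0 °C
Reagents that add atoms: 3-chloroperoxybenzoic acid, OOC(=O)c1cccc(Cl)c1
Why: Prilezhaev epoxidation from the α face of the exocyclic alkene, the β face being blocked by the axial C10 methyl group on the adjacent carbon, which places the new C9–O bond α (axial) and C11 β.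

**Step 16**
Reactants: 27 furan-3-ylmethanol
Product: 30 [2-(trimethylsilyl)furan-3-yl]methanol, via dilithio alkoxide 28 (not isolated), via bis-silyl ether 29 (not isolated)
Conditions: n-BuLi (2.2 equiv), DME, 0 °C; Me3SiCl (2.2 equiv), −78 → 23 °C; then K2CO3, MeOH, 23 °C
Reagents that add atoms: chlorotrimethylsilane, C[Si](C)(C)Cl
Why: the lithium alkoxide directs the second lithiation to the adjacent furan C2 (directed metalation), both lithium sites are silylated, and methanolysis then removes only the labile O-silyl group, leaving the C-silyl group that later marks the lactone carbonyl.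

**Step 17**
Reactants: 30 [2-(trimethylsilyl)furan-3-yl]methanol
Product: 31 3-(chloromethyl)-2-(trimethylsilyl)furan
Conditions: PPh3, CCl4, MeCN, 0 → 23 °C
Reagents that add atoms: carbon tetrachloride, ClC(Cl)(Cl)Cl
Why: Appel chlorination under neutral conditions avoids protodesilylation of the acid-sensitive 2-silylfuran.

**Step 18**
Reactants: 26 the 9α,11-epoxide; 31 3-(chloromethyl)-2-(trimethylsilyl)furan
Product: 33 (1R,3R,4R,4aS,8aS)-4-hydroxy-3,4a,8,8-tetramethyl-4-{2-[2-(trimethylsilyl)furan-3-yl]ethyl}decahydronaphthalen-1-yl acetate, via Grignard reagent 32 (not isolated)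
Conditions: 31, Mg, THF, 0 °C; then CuI (10 mol%), 26, THF, −30 → 0 °C; aq. NH4Cl
Reagents that add atoms: none
Why: copper-catalysed SN2 opening of the 1,1-disubstituted epoxide at its CH2 (C11) forms the C11–C12 bond and frees the tertiary 9α-alkoxide with the configuration fixed in step 15, while the 2-silyl group blocks reaction through the furan C2 position and the hindered axial acetate is not attacked at low temperature.

**Step 19**
Reactants: 33 (1R,3R,4R,4aS,8aS)-4-hydroxy-3,4a,8,8-tetramethyl-4-{2-[2-(trimethylsilyl)furan-3-yl]ethyl}decahydronaphthalen-1-yl acetate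
Product: 34 (1R,3R,4R,4aS,8aS)-4-hydroxy-3,4a,8,8-tetramethyl-4-[2-(2-oxo-2,5-dihydrofuran-3-yl)ethyl]decahydronaphthalen-1-yl acetate (CNP0205088.1)
Conditions: CH3CO3H (32% in AcOH), NaOAc, CH2Cl2, 0 → 23 °C
Reagents that add atoms: peracetic acid, CC(=O)OO
Why: peracid oxidation of a 2-silylfuran to a butenolide, in which the peracid attacks ipso at the silicon-bearing C16, silicon is lost and the 2-hydroxyfuran tautomerises to the conjugated 2(5H)-furanone, so the carbonyl ends up at C16 next to C13 as the target requires.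

**Compound list**
1 | 2,2,6-trimethylcyclohexan-1-one (racemic) | CC1CCCC(C)(C)C1=O | starting material
2 | allyl chloroformate | C=CCOC(=O)Cl | starting material
3 | lithium 2,6,6-trimethylcyclohex-1-en-1-olate | [Li]OC1=C(C)CCCC1(C)C | intermediate (not isolated)
4 | allyl 2,6,6-trimethylcyclohex-1-en-1-yl carbonate | C=CCOC(=O)OC1=C(C)CCCC1(C)C | intermediate
5 | (R)-2-allyl-2,6,6-trimethylcyclohexan-1-one | C=CC[C@@]1(C)CCCC(C)(C)C1=O | intermediate
6 | (R)-2,2,6-trimethyl-6-[(E)-prop-1-en-1-yl]cyclohexan-1-one | C/C=C/[C@@]1(C)CCCC(C)(C)C1=O | intermediate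
7 | 3-methyl-5-[(1R)-1,3,3-trimethyl-2-oxocyclohexyl]-1,2,4-trioxolane (ozonide of 6, mixture at the trioxolane carbons) | CC1OOC(O1)[C@@]1(C)CCCC(C)(C)C1=O | intermediate (not isolated)
8 | (1R)-1,3,3-trimethyl-2-oxocyclohexane-1-carbaldehyde | O=C[C@@]1(C)CCCC(C)(C)C1=O | intermediate
9 | (E)-but-2-ene | C/C=C/C | starting material
10 | (E)-but-2-en-1-ylpotassium | C/C=C/C[K] | intermediate (not isolated)
11 | (E)-but-2-en-1-ylbis(isopinocampheyl)borane, isopinocampheyl groups of the (−)-α-pinene series | C/C=C/CB([C@H]1C[C@H]2C[C@H](C2(C)C)[C@@H]1C)[C@H]1C[C@H]2C[C@H](C2(C)C)[C@@H]1C | intermediate (not isolated)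
12 | bis(isopinocampheyl)borinic ester of alcohol 13 | C=C[C@@H](C)[C@@H](OB([C@H]1C[C@H]2C[C@H](C2(C)C)[C@@H]1C)[C@H]1C[C@H]2C[C@H](C2(C)C)[C@@H]1C)[C@@]1(C)CCCC(C)(C)C1=O | intermediate (not isolated)
13 | (2R)-2-[(1R,2R)-1-hydroxy-2-methylbut-3-en-1-yl]-2,6,6-trimethylcyclohexan-1-one | C=C[C@@H](C)[C@@H](O)[C@@]1(C)CCCC(C)(C)C1=O | intermediate
14 | (2R)-2-[(1R,2R)-1-(tert-butyldimethylsilyloxy)-2-methylbut-3-en-1-yl]-2,6,6-trimethylcyclohexan-1-one | C=C[C@@H](C)[C@@H](O[Si](C)(C)C(C)(C)C)[C@@]1(C)CCCC(C)(C)C1=O | intermediate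
15 | B-alkyl-9-borabicyclo[3.3.1]nonane from 14 (boron on the terminal carbon, future C6) | C1CC2CCCC(C1)B2CC[C@@H](C)[C@@H](O[Si](C)(C)C(C)(C)C)[C@@]1(C)CCCC(C)(C)C1=O | intermediate (not isolated)
16 | (2R)-2-[(1R,2R)-1-(tert-butyldimethylsilyloxy)-4-hydroxy-2-methylbutyl]-2,6,6-trimethylcyclohexan-1-one | OCC[C@@H](C)[C@@H](O[Si](C)(C)C(C)(C)C)[C@@]1(C)CCCC(C)(C)C1=O | intermediate
17 | (3R,4R)-4-(tert-butyldimethylsilyloxy)-3-methyl-4-[(1R)-1,3,3-trimethyl-2-oxocyclohexyl]butanoic acid | OC(=O)C[C@@H](C)[C@@H](O[Si](C)(C)C(C)(C)C)[C@@]1(C)CCCC(C)(C)C1=O | intermediate (not isolated)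
18 | methyl (3R,4R)-4-(tert-butyldimethylsilyloxy)-3-methyl-4-[(1R)-1,3,3-trimethyl-2-oxocyclohexyl]butanoate | COC(=O)C[C@@H](C)[C@@H](O[Si](C)(C)C(C)(C)C)[C@@]1(C)CCCC(C)(C)C1=O | intermediate
19 | tert-butyl{[(1R,2R,8aS)-4-methoxy-2,5,5,8a-tetramethyl-1,2,3,5,6,7,8,8a-octahydronaphthalen-1-yl]oxy}dimethylsilane (C5=C6 methyl enol ether) | COC=1C[C@@H](C)[C@@H](O[Si](C)(C)C(C)(C)C)[C@@]2(C)CCCC(C)(C)C=12 | intermediate (not isolated)
20 | (3R,4R,4aS,8aS)-4-(tert-butyldimethylsilyloxy)-3,4a,8,8-tetramethyloctahydronaphthalen-1(2H)-one | O=C1C[C@@H](C)[C@@H](O[Si](C)(C)C(C)(C)C)[C@@]2(C)CCCC(C)(C)[C@H]12 | intermediate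
21 | (1R,3R,4R,4aS,8aS)-4-(tert-butyldimethylsilyloxy)-3,4a,8,8-tetramethyldecahydronaphthalen-1-ol | O[C@@H]1C[C@@H](C)[C@@H](O[Si](C)(C)C(C)(C)C)[C@@]2(C)CCCC(C)(C)[C@H]12 | intermediate
22 | (1R,3R,4R,4aS,8aS)-4-(tert-butyldimethylsilyloxy)-3,4a,8,8-tetramethyldecahydronaphthalen-1-yl acetate | CC(=O)O[C@@H]1C[C@@H](C)[C@@H](O[Si](C)(C)C(C)(C)C)[C@@]2(C)CCCC(C)(C)[C@H]12 | intermediate
23 | (1R,3R,4R,4aS,8aS)-4-hydroxy-3,4a,8,8-tetramethyldecahydronaphthalen-1-yl acetate | CC(=O)O[C@@H]1C[C@@H](C)[C@@H](O)[C@@]2(C)CCCC(C)(C)[C@H]12 | intermediate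
24 | (1R,3R,4aS,8aS)-3,4a,8,8-tetramethyl-4-oxodecahydronaphthalen-1-yl acetate | CC(=O)O[C@@H]1C[C@@H](C)C(=O)[C@@]2(C)CCCC(C)(C)[C@H]12 | intermediate
25 | (1R,3R,4aS,8aS)-3,4a,8,8-tetramethyl-4-methylidenedecahydronaphthalen-1-yl acetate | CC(=O)O[C@@H]1C[C@@H](C)C(=C)[C@@]2(C)CCCC(C)(C)[C@H]12 | intermediate
26 | 9α,11-epoxide of 25 (spiro-oxirane at C9, oxygen α, 9R; 6β-OAc, 8α-Me, 5α-H, 10β-Me) | CC(=O)O[C@@H]1C[C@@H](C)[C@]3(CO3)[C@@]2(C)CCCC(C)(C)[C@H]12 | intermediate
27 | furan-3-ylmethanol | OCc1ccoc1 | starting material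
28 | lithium (2-lithiofuran-3-yl)methanolate | [Li]OCc1ccoc1[Li] | intermediate (not isolated)
29 | trimethyl{3-[(trimethylsilyloxy)methyl]furan-2-yl}silane | C[Si](C)(C)OCc1ccoc1[Si](C)(C)C | intermediate (not isolated)
30 | [2-(trimethylsilyl)furan-3-yl]methanol | OCc1ccoc1[Si](C)(C)C | intermediate
31 | 3-(chloromethyl)-2-(trimethylsilyl)furan | ClCc1ccoc1[Si](C)(C)C | intermediate
32 | {[2-(trimethylsilyl)furan-3-yl]methyl}magnesium chloride | Cl[Mg]Cc1ccoc1[Si](C)(C)C | intermediate (not isolated)
33 | (1R,3R,4R,4aS,8aS)-4-hydroxy-3,4a,8,8-tetramethyl-4-{2-[2-(trimethylsilyl)furan-3-yl]ethyl}decahydronaphthalen-1-yl acetate | CC(=O)O[C@@H]1C[C@@H](C)[C@](O)(CCc3ccoc3[Si](C)(C)C)[C@@]2(C)CCCC(C)(C)[C@H]12 | intermediate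
34 | (1R,3R,4R,4aS,8aS)-4-hydroxy-3,4a,8,8-tetramethyl-4-[2-(2-oxo-2,5-dihydrofuran-3-yl)ethyl]decahydronaphthalen-1-yl acetate (6β-acetoxy-9α-hydroxylabd-13-en-16,15-olide) | CC(=O)O[C@@H]1C[C@@H](C)[C@](O)(CCC2=CCOC2=O)[C@@]2(C)CCCC(C)(C)[C@H]12 | target

**Step count**
Total step count: 19.
Longest linear sequence: 17 steps (steps 1–15, 18 and 19; steps 16 and 17 prepare chloride 31).

**Steps most likely to fail**

1. Step 9. The ketyl of the doubly neopentyl C5 ketone may be reduced to the carbinol, couple intermolecularly, or the titanium diolate may not lose its oxygens, so that ring closure and deoxygenation do not occur in one operation. The fallback sets out from alcohol 16 and comes back at ketone 20, building the C5–C6 bond and removing the C5 oxygen in separate, known operations. Parikh–Doering oxidation (SO3·pyridine, DMSO, Et3N) of 16 should give the keto aldehyde (3R,4R)-4-(tert-butyldimethylsilyloxy)-3-methyl-4-[(1R)-1,3,3-trimethyl-2-oxocyclohexyl]butanal F1. SmI2 in THF with t-BuOH (−78 → 0 °C) should then effect the intramolecular ketone–aldehyde pinacol coupling within a samarium chelate to the cis-5,6-diol F2. A second Parikh–Doering oxidation, which does not cleave 1,2-diols, should convert the secondary C6 hydroxyl into the α-ketol F3. SmI2 in THF/MeOH at −78 °C should finally cleave the tertiary α-hydroxyl reductively, and protonation of the samarium enolate at C5 from the α face should give 20.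

2. Step 18. The organomagnesium reagent may attack the 6-acetate, or the opening at the neopentyl-type C11 may be slow enough for the furylmethyl reagent to homocouple. The fallback sets out from epoxide 26 and comes back at 33, taking the acetate out of the organometallic step. Methanolysis (K2CO3, MeOH, 23 °C) should give the epoxy alcohol F4; an excess of reagent 32 with CuI (THF, 0 → 23 °C) should open it to the 6β,9α-diol F5; and Ac2O, DMAP, pyridine should acetylate only the secondary 6β-hydroxyl, the tertiary 9α-hydroxyl being inert, to give 33.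

3. Step 15. Oxygen delivery to the exocyclic alkene may show poor or reversed facial selectivity. The fallback sets out from alkene 25 and comes back at epoxide 26, letting a nucleophile rather than the oxidant set C9. N-Bromosuccinimide in aqueous THF should give the bromohydrin F6: the bromonium ion forms reversibly, and the product-determining attack of water at the tertiary C9 occurs axially from the α face, away from the C10 methyl group, so the hydroxyl is placed α whichever face the electrophile prefers. NaH in THF at 0 °C should then close F6 to epoxide 26 with the oxygen on the α face.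

**Further compounds**
F1 | step 9 | (3R,4R)-4-(tert-butyldimethylsilyloxy)-3-methyl-4-[(1R)-1,3,3-trimethyl-2-oxocyclohexyl]butanal | O=CC[C@@H](C)[C@@H](O[Si](C)(C)C(C)(C)C)[C@@]1(C)CCCC(C)(C)C1=O
F2 | step 9 | (3R,4R,4aR)-4-(tert-butyldimethylsilyloxy)-3,4a,8,8-tetramethyloctahydronaphthalene-1,8a(1H)-diol (cis-5,6-diol in labdane numbering; configuration at C5 and C6 not controlled and later erased) | OC1C[C@@H](C)[C@@H](O[Si](C)(C)C(C)(C)C)[C@@]2(C)CCCC(C)(C)C12O
F3 | step 9 | (3R,4R,4aR)-4-(tert-butyldimethylsilyloxy)-8a-hydroxy-3,4a,8,8-tetramethyloctahydronaphthalen-1(2H)-one (α-ketol; C5 configuration later erased) | O=C1C[C@@H](C)[C@@H](O[Si](C)(C)C(C)(C)C)[C@@]2(C)CCCC(C)(C)C12O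
F4 | step 18 | 9α,11-epoxy-6β-alcohol (deacetylated 26) | O[C@@H]1C[C@@H](C)[C@]3(CO3)[C@@]2(C)CCCC(C)(C)[C@H]12
F5 | step 18 | (1R,3R,4R,4aS,8aS)-3,4a,8,8-tetramethyl-4-{2-[2-(trimethylsilyl)furan-3-yl]ethyl}decahydronaphthalene-1,4-diol | O[C@@H]1C[C@@H](C)[C@](O)(CCc3ccoc3[Si](C)(C)C)[C@@]2(C)CCCC(C)(C)[C@H]12
F6 | step 15 | (1R,3R,4R,4aS,8aS)-4-(bromomethyl)-4-hydroxy-3,4a,8,8-tetramethyldecahydronaphthalen-1-yl acetate | CC(=O)O[C@@H]1C[C@@H](C)[C@](O)(CBr)[C@@]2(C)CCCC(C)(C)[C@H]12
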